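**Plan**
1. Retrosynthesis: the quinone goes back to its hydroquinone. The six-membered ring is cut at C4–C5 (quinone numbering, furyl on C2) and contracted to a 4-hydroxy-4-vinylcyclobut-2-enone. The carbinol–vinyl bond, the ester C–O bond and the furan C2–cyclobutene bond are cut next, then the prenyl C=C (cross-metathesis) and the carbinol C–C bond (allylation).
2. Forward: the furan ring is purchased. The side chain is built on it first, the four-membered ring is attached at furan C2, the ester is made, a vinyl group is added, the four-membered ring is expanded to the six-membered ring, and the hydroquinone is oxidised.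
3. Enabling feature: the ring is a 2-monosubstituted cyclohexa-2,5-diene-1,4-dione. C4(=O) and C1(=O) map onto the C=O and C–OH carbons of a cyclobutenone, C3H=C2(furyl) onto its ring alkene and C6H=C5H onto a vinyl group. Because only C2 is substituted, either mode of vinyl addition to the 3-furylcyclobutenedione leads to the same ring.
4. Stereochemistry: the single (R) carbinol centre comes from catalyst-controlled Re-face allylboration in step 1; no later step breaks a bond at that carbon.

Key step: step 6

Remark on the chemistry: 5-bromofuran-3-carbaldehyde (1) is taken as a catalogue building block.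

**Step 1**
Reactants: 1 5-bromofuran-3-carbaldehyde; 2 allylboronic acid pinacol ester
Product: 4 (R)-1-(5-bromofuran-3-yl)but-3-en-1-ol, via boronate ester 3 (not isolated)
Conditions: 2 (1.2 equiv), (R)-TRIP phosphoric acid (5 mol %), toluene, −30 °C; aqueous work-up
Reagents that add atoms: allylboronic acid pinacol ester, C=CCB1OC(C)(C)C(C)(C)O1
Why: Chiral phosphoric acid-catalysed allylboration runs through a closed six-membered chair transition state in which the (R)-catalyst hydrogen-bonds to the boronate and should direct the allyl group to the Re face of the aldehyde, which sets the (R) carbinol centre.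

**Step 2**
Reactants: 4 (R)-1-(5-bromofuran-3-yl)but-3-en-1-ol; 5 2-methylbut-2-ene
Product: 6 (R)-1-(5-bromofuran-3-yl)-4-methylpent-3-en-1-ol
Conditions: 5 (excess, co-solvent), second-generation Grubbs catalyst (H2IMes)(PCy3)Cl2Ru=CHPh (3 mol %), CH2Cl2, 40 °C, sealed vessel
Reagents that add atoms: 2-methylbut-2-ene, CC=C(C)C
Why: Olefin cross-metathesis of a terminal alkene with excess 2-methylbut-2-ene should give the dimethyl-substituted alkene with loss of propene, the free alcohol and the bromofuran being tolerated and no alkene geometry arising.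

**Step 3**
Reactants: 6 (R)-1-(5-bromofuran-3-yl)-4-methylpent-3-en-1-ol; 7 diisopropyl squarate
Product: 11 3-[4-[(1R)-1-hydroxy-4-methylpent-3-en-1-yl]furan-2-yl]cyclobut-3-ene-1,2-dione, via dilithiated furan 8 (not isolated), via squarate adduct 9 (not isolated), via ring diol 10 (not isolated)
Conditions: n-BuLi (2.1 equiv), THF, −78 °C; cannulated into 7, THF, −78 °C; iBu2AlH (2.5 equiv), −78 to 0 °C; then 1 M aq. HCl, THF, 0 °C to rt
Reagents that add atoms: diisopropyl squarate, CC(C)OC1=C(OC(C)C)C(=O)C1=O; water, O
Why: O-deprotonation and bromine–lithium exchange give a 2-furyllithium that adds 1,2 to one squarate carbonyl, iBu2AlH reduces the remaining vinylogous-ester carbonyl, and aqueous acid ionises the two ring carbinols in turn (furfuryl-type and alkoxy-stabilised allyl cations) so that water enters at the isopropoxy-bearing carbons and isopropanol leaves, which is the two-fold 1,2-addition and hydrolytic transposition used to make substituted cyclobutenediones from squarates.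

**Step 4**
Reactants: 11 3-[4-[(1R)-1-hydroxy-4-methylpent-3-en-1-yl]furan-2-yl]cyclobut-3-ene-1,2-dione; 12 3-methylbutanoyl chloride
Product: 13 (R)-1-[5-(3,4-dioxocyclobut-1-en-1-yl)furan-3-yl]-4-methylpent-3-en-1-yl 3-methylbutanoate
Conditions: 12 (1.2 equiv), pyridine (2 equiv), CH2Cl2, −20 to 0 °C
Reagents that add atoms: 3-methylbutanoyl chloride, CC(C)CC(=O)Cl
Why: Acylation of a secondary alcohol with an acid chloride and pyridine should proceed with retention because the C–O bond at the stereocentre is not broken, and the dione has no enolisable hydrogen and offers a tertiary amine no productive reaction.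

**Step 5**
Reactants: 13 (R)-1-[5-(3,4-dioxocyclobut-1-en-1-yl)furan-3-yl]-4-methylpent-3-en-1-yl 3-methylbutanoate; 14 vinylmagnesium bromide
Product: 15 (R)-1-[5-(4-hydroxy-3-oxo-4-vinylcyclobut-1-en-1-yl)furan-3-yl]-4-methylpent-3-en-1-yl 3-methylbutanoate (both epimers at the ring carbinol)
Conditions: CH2=CHMgBr (1.1 equiv), THF, −78 °C; then aq. NH4Cl
Reagents that add atoms: vinylmagnesium bromide, C=C[Mg]Br
Why: Grignard 1,2-addition to the strained cyclobutenedione carbonyl at −78 °C should outrun attack on the ester and is expected at the cross-conjugated carbonyl next to the furyl-bearing carbon, while attack at the other carbonyl would lead to the same hydroquinone in step 6 and the configuration of the new ring carbinol is lost there.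

**Step 6**
Reactants: 15 (R)-1-[5-(4-hydroxy-3-oxo-4-vinylcyclobut-1-en-1-yl)furan-3-yl]-4-methylpent-3-en-1-yl 3-methylbutanoate
Product: 18 (R)-1-[5-(2,5-dihydroxyphenyl)furan-3-yl]-4-methylpent-3-en-1-yl 3-methylbutanoate, via dienylketene 16 (not isolated), via cyclohexadienone 17 (not isolated)
Conditions: toluene (degassed, 0.02 M), 110 °C, Ar
Reagents that add atoms: none
Why: Heating should open the cyclobutenone by thermal conrotatory 4π-electrocyclic cleavage of the C(=O)–C(OH) ring bond, which releases the strain of the four-membered ring and gives the (Z)-dienylketene 16 with the ketene carbon and the vinyl terminus on the same side of the central alkene. A thermal disrotatory 6π-electrocyclisation then joins the ketene carbon to the terminal vinyl carbon (the C4–C5 bond of the later quinone), closing the six-membered carbocycle as cyclohexadienone 17, and enolisation of its CH2–C=O unit gives the aromatic hydroquinone 18. The closest known reaction type is the thermal ring expansion of 4-alkenyl-4-hydroxycyclobutenones to hydroquinones, the alkenyl counterpart of the Moore rearrangement. No stereocentre is created, since the ring carbinol carbon of 15 becomes planar and the side-chain (R) centre is remote from the reacting π-system. The step needs torquoselectivity in the ring opening, which the electron-donating 4-hydroxyl secures by rotating outward so that the vinyl group turns inward toward the ketene. It also needs the 6π-closure to outrun capture of the ketene by the hydroxyl group, which the cis-placed vinyl group and high dilution favour, and the furan, the trisubstituted alkene and the ester should be inert to neutral heating.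

**Step 7**
Reactants: 18 (R)-1-[5-(2,5-dihydroxyphenyl)furan-3-yl]-4-methylpent-3-en-1-yl 3-methylbutanoate
Product: 19 (R)-1-[5-(3,6-dioxocyclohexa-1,4-dien-1-yl)furan-3-yl]-4-methylpent-3-en-1-yl 3-methylbutanoate
Conditions: Ag2O (2 equiv), MgSO4, Et2O, rt, dark
Reagents that add atoms: none
Why: Two-electron oxidation of a hydroquinone to the 1,4-benzoquinone by Ag2O under neutral anhydrous conditions should leave the furan, the alkene, the ester and the stereocentre untouched.

**Compound list**
1 | 5-bromofuran-3-carbaldehyde | O=Cc1coc(Br)c1 | starting material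
2 | allylboronic acid pinacol ester | C=CCB1OC(C)(C)C(C)(C)O1 | starting material
3 | pinacol boronate ester of 4 | C=CC[C@@H](OB1OC(C)(C)C(C)(C)O1)c1coc(Br)c1 | intermediate
4 | (R)-1-(5-bromofuran-3-yl)but-3-en-1-ol | C=CC[C@@H](O)c1coc(Br)c1 | intermediate
5 | 2-methylbut-2-ene | CC=C(C)C | starting material
6 | (R)-1-(5-bromofuran-3-yl)-4-methylpent-3-en-1-ol | CC(C)=CC[C@@H](O)c1coc(Br)c1 | intermediate
7 | diisopropyl squarate (3,4-diisopropoxycyclobut-3-ene-1,2-dione) | CC(C)OC1=C(OC(C)C)C(=O)C1=O | starting material
8 | lithium (R)-1-(5-lithiofuran-3-yl)-4-methylpent-3-en-1-olate | CC(C)=CC[C@@H](O[Li])c1coc([Li])c1 | intermediate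
9 | 4-hydroxy-4-[4-[(1R)-1-hydroxy-4-methylpent-3-en-1-yl]furan-2-yl]-2,3-diisopropoxycyclobut-2-en-1-one (present as its dilithium alkoxide, both ring epimers) | CC(C)=CC[C@@H](O)c1coc(C2(O)C(OC(C)C)=C(OC(C)C)C2=O)c1 | intermediate
10 | 1-[4-[(1R)-1-hydroxy-4-methylpent-3-en-1-yl]furan-2-yl]-3,4-diisopropoxycyclobut-3-ene-1,2-diol (present as its metal alkoxide, diastereomer mixture) | CC(C)=CC[C@@H](O)c1coc(C2(O)C(OC(C)C)=C(OC(C)C)C2O)c1 | intermediate
11 | 3-[4-[(1R)-1-hydroxy-4-methylpent-3-en-1-yl]furan-2-yl]cyclobut-3-ene-1,2-dione | CC(C)=CC[C@@H](O)c1coc(C2=CC(=O)C2=O)c1 | intermediate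
12 | 3-methylbutanoyl chloride (isovaleryl chloride) | CC(C)CC(=O)Cl | starting material
13 | (R)-1-[5-(3,4-dioxocyclobut-1-en-1-yl)furan-3-yl]-4-methylpent-3-en-1-yl 3-methylbutanoate | CC(C)=CC[C@@H](OC(=O)CC(C)C)c1coc(C2=CC(=O)C2=O)c1 | intermediate
14 | vinylmagnesium bromide | C=C[Mg]Br | starting material
15 | (R)-1-[5-(4-hydroxy-3-oxo-4-vinylcyclobut-1-en-1-yl)furan-3-yl]-4-methylpent-3-en-1-yl 3-methylbutanoate | CC(C)=CC[C@@H](OC(=O)CC(C)C)c1coc(C2=CC(=O)C2(O)C=C)c1 | intermediate
16 | (R)-1-[5-[(3Z)-4-hydroxy-1-oxohexa-1,3,5-trien-3-yl]furan-3-yl]-4-methylpent-3-en-1-yl 3-methylbutanoate (dienylketene) | CC(C)=CC[C@@H](OC(=O)CC(C)C)c1coc(C(/C=C=O)=C(\O)C=C)c1 | intermediate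
17 | (R)-1-[5-(6-hydroxy-3-oxocyclohexa-1,5-dien-1-yl)furan-3-yl]-4-methylpent-3-en-1-yl 3-methylbutanoate (cyclohexadienone) | CC(C)=CC[C@@H](OC(=O)CC(C)C)c1coc(C2=CC(=O)CC=C2O)c1 | intermediate
18 | (R)-1-[5-(2,5-dihydroxyphenyl)furan-3-yl]-4-methylpent-3-en-1-yl 3-methylbutanoate | CC(C)=CC[C@@H](OC(=O)CC(C)C)c1coc(-c2cc(O)ccc2O)c1 | intermediate
19 | (R)-1-[5-(3,6-dioxocyclohexa-1,4-dien-1-yl)furan-3-yl]-4-methylpent-3-en-1-yl 3-methylbutanoate | CC(C)=CC[C@@H](OC(=O)CC(C)C)c1coc(C2=CC(=O)C=CC2=O)c1 | target

**Step count**
Total steps: 7. Longest linear sequence: 7 steps (from 1).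

**Steps most likely to fail**

Step 3. The hydride transfer to the alkoxide-bearing adduct may be incomplete. In the acidic transposition the side-chain carbinol may ionise (erosion of enantiopurity) or HCl may add to the trisubstituted alkene. The fallback sets out from 6 and puts the ester in place before the four-membered ring. Acylation of 6 with 12 and pyridine in CH2Cl2 should give (R)-1-(5-bromofuran-3-yl)-4-methylpent-3-en-1-yl 3-methylbutanoate F1. Bromine–magnesium exchange with iPrMgCl·LiCl (THF, −15 °C) should give the ester-tolerant furylmagnesium chloride F2, which is added to 7 at −78 °C to give the isolable squarate adduct F3. Chelation-controlled reduction of its ring ketone with Zn(BH4)2 (Et2O, −20 °C) should give the ring diol F4. Hydrolytic transposition under mild acid (oxalic acid on wet silica, CH2Cl2) should then give 13, so the route is rejoined at 13 and step 4 is no longer needed.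

Step 5. Conjugate addition of the Grignard reagent to the unsubstituted ring carbon, or attack on the isovalerate, may compete with carbonyl addition. The fallback sets out from 11 and moves the carbon–carbon bond formation ahead of the esterification. The less basic, more oxophilic vinylcerium dichloride F5, prepared from 14 and CeCl3 (2.5 equiv, THF, −78 °C), is added to 11 and should give the diol 4-hydroxy-3-[4-[(1R)-1-hydroxy-4-methylpent-3-en-1-yl]furan-2-yl]-4-vinylcyclobut-2-en-1-one F6. Selective acylation of its secondary hydroxyl with 12 and pyridine at −20 °C, the tertiary ring carbinol staying free, should give 15, where the route is rejoined.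

Step 6. Capture of the ketene by the free tertiary hydroxyl (lactonisation to a butenolide) may outrun the 6π-closure, and the free hydroquinone may degrade by air oxidation at 110 °C. The fallback sets out from 15 and masks the hydroxyl. Silylation with 1-(trimethylsilyl)imidazole (CH2Cl2, rt) should give the trimethylsilyl ether of 15 F7. Its thermolysis (degassed toluene, 110 °C) runs the same ring opening and closure and should give the mono-silylated hydroquinone F8. Brief treatment with AcOH/H2O/THF should remove the silyl group and give 18, where the route is rejoined.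

**Further compounds**
F1 | step 3 | (R)-1-(5-bromofuran-3-yl)-4-methylpent-3-en-1-yl 3-methylbutanoate | CC(C)=CC[C@@H](OC(=O)CC(C)C)c1coc(Br)c1
F2 | step 3 | [4-[(1R)-4-methyl-1-(3-methylbutanoyloxy)pent-3-en-1-yl]furan-2-yl]magnesium chloride | CC(C)=CC[C@@H](OC(=O)CC(C)C)c1coc([Mg]Cl)c1
F3 | step 3 | (R)-1-[5-(1-hydroxy-2,3-diisopropoxy-4-oxocyclobut-2-en-1-yl)furan-3-yl]-4-methylpent-3-en-1-yl 3-methylbutanoate | CC(C)=CC[C@@H](OC(=O)CC(C)C)c1coc(C2(O)C(OC(C)C)=C(OC(C)C)C2=O)c1
F4 | step 3 | (R)-1-[5-(1,4-dihydroxy-2,3-diisopropoxycyclobut-2-en-1-yl)furan-3-yl]-4-methylpent-3-en-1-yl 3-methylbutanoate | CC(C)=CC[C@@H](OC(=O)CC(C)C)c1coc(C2(O)C(OC(C)C)=C(OC(C)C)C2O)c1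
F5 | step 5 | vinylcerium dichloride | C=C[Ce](Cl)Cl
F6 | step 5 | 4-hydroxy-3-[4-[(1R)-1-hydroxy-4-methylpent-3-en-1-yl]furan-2-yl]-4-vinylcyclobut-2-en-1-one | CC(C)=CC[C@@H](O)c1coc(C2=CC(=O)C2(O)C=C)c1
F7 | step 6 | (R)-1-[5-(3-oxo-4-trimethylsilyloxy-4-vinylcyclobut-1-en-1-yl)furan-3-yl]-4-methylpent-3-en-1-yl 3-methylbutanoate | CC(C)=CC[C@@H](OC(=O)CC(C)C)c1coc(C2=CC(=O)C2(O[Si](C)(C)C)C=C)c1
F8 | step 6 | (R)-1-[5-(5-hydroxy-2-trimethylsilyloxyphenyl)furan-3-yl]-4-methylpent-3-en-1-yl 3-methylbutanoate | CC(C)=CC[C@@H](OC(=O)CC(C)C)c1coc(-c2cc(O)ccc2O[Si](C)(C)C)c1
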